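The earlier runs and the new flask come from a simulation from invented constants, noise included.

| setting | violet | green | flask |
|---|---|---|---|
| starting material | 5 mM | 5 mM | 5.0 mM |
| reagent | 4.2 mM | 6.6 mM | 3.00 mM |
| second substrate | 5 mM | 5 mM | 5.00 mM |
| third substrate | 2.5 mM | 2.5 mM | 2.50 mM |
| protic impurity | 1.5 mM | 1.5 mM | 1.50 mM |
| remark | run made earlier | run made earlier |  |
| time |  |  | 25 min |

| run | time / min | starting material / % | target / % |
|---|---|---|---|
| violet | 1.33 | 61 | 42 |
| violet | 4.00 | 60 | 41 |
| violet | 8.00 | 63 | 41 |
| violet | 10.0 | 62 | 39 |
| violet | 15.0 | 59 | 39 |
| violet | 20.0 | 60 | 38 |
| green | 1.50 | 35 | 61 |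
| green | 2.50 | 37 | 62 |
| green | 4.00 | 36 | 64 |
| green | 8.00 | 39 | 63 |
| green | 12.0 | 39 | 62 |
| green | 20.0 | 34 | 61 |

(each reading ± 1.5 percentage points)

- the reaction counts as stopped when no species that holds the starting material changes by six tenths of a point or more over the second half of the time

- the state of affairs at 25 min: stopped, and by what, or still going (all of the starting material has reacted / the reagent has run out first / forward and back rates have come level / it is still moving)
- conversion of starting material at 25 min
- amount of target at 25 min, in percent of the starting material charged

Target made per reagent charged was the ratio I went to first. The violet run averaged 2.00 mM of target from 4.2 mM of reagent, a ratio of 0.476. The green run averaged 3.11 mM from 6.6 mM, a ratio of 0.471. Both runs looked flat from their first readings, which came far earlier than the 25 min asked, so I treated each plateau as an end state. Starting material and target summed to 101 % in the violet reading at 4.00 min, so I took conversion and target as one number.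

Next I wrote the reagent's balance: what was charged went to target or to the second and third substrates. If reagent was the limiting reagent and the three substrates shared it in steady proportion, target had to be a fixed share of the charge. I took the mean, 0.474, as s, the capture share: target formed per reagent charged. For the new flask, s times 3.00 mM gave 1.42 mM of target, which is 28.4 % of the 5.0 mM of starting material.

The weak link was whether the full charge of reagent counted. Taking the protic impurity's 1.5 mM off the charge turned the ratios into 0.741 and 0.609, which lay further apart than the first pair, so I kept the full charge.

The forecast differed from my figure. It said the reagent has run out first, with conversion 23 % (18 % to 28 %) and target 23 % (18 % to 28 %), holding that the impurity “should destroy 1.5 mM of reagent first”.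

The new flask gave conversion 28.4 % and target 28.4 %, and the outcome was that the reagent has run out first. These steps stood behind it:

    starting material + reagent → target (k = 36.0 M⁻¹ s⁻¹)
    second substrate + reagent → second product (k = 29.0 M⁻¹ s⁻¹)
    third substrate + reagent → third product (k = 43.0 M⁻¹ s⁻¹)
    second substrate ⇌ dormant form (K = 0.550, k = 0.130 s⁻¹)
    second substrate + protic impurity → quenched substrate (k = 190 M⁻¹ s⁻¹)

By 1.25 min the new flask already held 28.4 % of target, made while reagent was present and the steps to target, second product and third product ran side by side. At 2.50 min reagent stood at 0 % and protic impurity at 0 %. At 25.0 min the reagent's balance in the new flask held 1.42 mM of target, 0.759 mM of second product and 0.822 mM of third product, summing to 3.00 mM, so s here was 0.473. For the neighbour flask with 7.5 mM of reagent, s gives 71.1 %, and that flask held 71.4 % of target.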